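5 questions stand on 4 flasks: which one holds the most G, and how much G each holds at the end.

| flask | L | E | J | temperature | remark | time |
|---|---|---|---|---|---|---|
| epsilon | 18 mM | 0.45 mM | 0.45 mM | −25 °C | run made earlier |  |
| eta | 18 mM | 0.68 mM | 0.45 mM | 10 °C | run made earlier |  |
| theta | 9 mM | 0.90 mM | 0.45 mM | −25 °C | run made earlier |  |
| cedar | 18 mM | 0.900 mM | 0.45 mM | 40 °C |  | 8.0 h |
| alder | 18 mM | 0.900 mM | 0.45 mM | −20 °C |  | 8.0 h |
| birch | 18 mM | 0.900 mM | 0.45 mM | 10 °C |  | 8.0 h |
| oak | 18 mM | 0.900 mM | 0.45 mM |  | at 40 °C until 2.5 h, from then on at −20 °C | 8.0 h |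

- epsilon (time / h: G / %, L / %): 25.0: 0.9, 99.1; 50.0: 1.9, 97.2; 72.0: 1.5, 97.2; 96.0: 2.9, 96.9; 120: 3.7, 96.2
- eta (time / h: G / %, L / %): 2.00: 1.3, 97.5; 6.00: 4.3, 93.8; 8.00: 5.8, 92.1; 12.0: 6.8, 89.8; 20.0: 10.7, 84.1
- theta (time / h: G / %, L / %): 25.0: 0.8, 99.4; 50.0: 2.1, 98.3; 72.0: 1.9, 97.7; 96.0: 3.8, 95.7; 120: 3.9, 95.8

(readings scatter by 0.5 percentage points)

- percent here means L units held: one D counts as two
- on the list of suspects stand: G -> X; L + J -> Q + G; L + Q -> G + Q; E + L -> Z; 2 L -> D

1. the best flask by amount of G, in percent of the L charged; "all alike" if 1.5 percentage points covers them all (cedar / alder / birch / oak / all alike)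
2. amount of G at the end, in percent of the L charged, cedar
3. amount of G at the end, in percent of the L charged, alder
4. amount of G at the end, in percent of the L charged, birch
5. amount of G at the end, in percent of the L charged, oak

Oak looks contradictory: it stands longer cold, 5.50 h at −20 °C, than hot, 2.5 h at 40 °C, yet I mean to count its cold hours as minutes.

Epsilon and theta differ in L by half and in E by twice, yet they read 3.7% and 3.9% of G at 120 h, inside a scatter of 0.5 percentage points. So I take percent of L per hour as the rate. Dividing G by time at the last readings, eta reads 17.4 times faster than epsilon. In logarithms that is 1.24 decades over 35.0 K, so the steepness is 0.0354 K⁻¹, the decades of rate gained per kelvin. A straight line in temperature is coarse, but I am working in powers of ten.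

Across oak's step of 60.0 K the steepness gives 2.12 decades, a factor 133. So oak's cold stretch is worth 2.48 min at 40 °C, and I expect oak to read like a flask stopped at 2.5 h. The same steepness says birch needs 92.3 h to match cedar's 8.0 h.

The forecast names cedar as best, with 18% in cedar, 0.4% in alder, 5.5% in birch and 9% in oak: “Oak freezes after about 9 %”.

The flask gives cedar as best, with 29.4% in cedar, 0.467% in alder, 5.13% in birch and 12.4% in oak. The forecast parts from this in cedar, by 11 points.

    G → X (k = 1.00 × 10⁻⁶ s⁻¹, Ea = 117 kJ mol⁻¹)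
    L + J → Q + G (k = 0.0820 L mol⁻¹ s⁻¹, Ea = 59.0 kJ mol⁻¹)
    L + Q → G + Q, rate k3*[Q]*[L] (k = 0.0300 L mol⁻¹ s⁻¹, Ea = 57.0 kJ mol⁻¹)
    E + L → Z (k = 0.00230 L mol⁻¹ s⁻¹, Ea = 71.0 kJ mol⁻¹)
    2 L → D (k = 2.40 × 10⁻⁴ L mol⁻¹ s⁻¹, Ea = 59.0 kJ mol⁻¹)
    (constants at 40 °C)

Oak bears the steepness out: its G reads 12.3% at 2.50 h and 12.4% at 8.00 h. Birch, the second flask, holds 29.8% of G and 55.4% of L at 80.0 h, while cedar holds 29.4% and 53.6% at 8.00 h, so birch's G has reached cedar's by then, ahead of the 92.3 h I reckoned. The main reason cedar's G stands where it does at 8.00 h is the depletion of J: J reads 0% of its charge by then, and cedar with J kept from depleting gives 91.7% of G instead of 29.4%.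

The numbers in the tables were generated by integration with constants of no real substance.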